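## Retrosynthetic overview

1. The tetronic acid is the only ring made and is closed last: ethyl propanoate enolate is acylated by a 1,3-dioxolan-4-one carried from L-malic acid, then lactonised. The furan is bought.
2. The CH2–C(Me)= bond next to the lactone comes from a visible-light Ir/Ni decarboxylative coupling of L-malic acid acetonide acid with a (Z)-alkenyl iodide.
3. The tertiary carbinol comes from chelation-controlled addition of 3-(furan-3-yl)propylmagnesium chloride to an α-methoxy methyl ketone.
4. The (E)-CH=CH comes from cross metathesis of methyl (S)-2-methoxybut-3-enoate with an iodo-diene made from (S)-β-citronellene (ozonolysis, then Stork–Zhao-type iodo-olefination).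
5. Stereocentres: C–OMe from methyl (S)-vinylglycolate, CHMe from (S)-β-citronellene, lactone C5 from L-malic acid, carbinol by 1,2-induction.

Assumption: (S)-β-citronellene, methyl (S)-2-hydroxybut-3-enoate and (S)-2,2-dimethyl-5-oxo-1,3-dioxolane-4-acetic acid (L-malic acid acetonide) are bought as single enantiomers.

## Route

Step 1
Reactants: 1 (S)-β-citronellene [(3S)-3,7-dimethylocta-1,6-diene]
Product: 3 (S)-4-methylhex-5-enal, via secondary ozonide 2 (not isolated)
Conditions: O3 (1.0 equiv, Sudan Red 7B end point), CH2Cl2, −78 °C; then Me2S, −78 → 20 °C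
Reagents that add atoms: ozone, O=[O+][O-]
Why: Chemoselective ozonolysis, because the electron-rich trisubstituted alkene reacts far faster than the monosubstituted vinyl group, and the stereocentre is not touched.

Step 2
Reactants: 3 (S)-4-methylhex-5-enal
Product: 4 (3S,6Z)-7-iodo-3-methylocta-1,6-diene
Conditions: EtPPh3I, n-BuLi, THF, 20 °C; I2, −78 °C; NaN(SiMe3)2, −20 °C; then 3, −78 → 20 °C
Reagents that add atoms: ethyltriphenylphosphonium iodide, CC[P+](c1ccccc1)(c1ccccc1)c1ccccc1.[I-]; iodine, II
Why: Stork–Zhao-type Wittig iodo-olefination with the unstabilised α-iodoethylidene ylide, whose kinetic cis-selectivity places iodine cis to the chain (Z, typically ≥10:1) and so fixes the geometry of the later trisubstituted alkene.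

Step 3
Reactants: 5 methyl (S)-2-hydroxybut-3-enoate
Product: 6 methyl (S)-2-methoxybut-3-enoate
Conditions: MeI, Ag2O, MeCN, 20 °C, dark
Reagents that add atoms: iodomethane, CI
Why: Purdie methylation, a silver-assisted SN2 O-alkylation without strong base, so the allylic α-stereocentre is not epimerised.

Step 4
Reactants: 4 (3S,6Z)-7-iodo-3-methylocta-1,6-diene; 6 methyl (S)-2-methoxybut-3-enoate (2.5 equiv)
Product: 7 methyl (2S,3E,5S,8Z)-9-iodo-2-methoxy-5-methyldeca-3,8-dienoate
Conditions: RuCl2(H2IMes)(=CH-C6H4-2-O-i-Pr) (second-generation Hoveyda–Grubbs catalyst, 5 mol%), 1,4-benzoquinone (10 mol%), CH2Cl2, 40 °C, N2 sparge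
Reagents that add atoms: none
Why: Olefin cross metathesis of two slowly dimerising allylically branched terminal alkenes gives the thermodynamic E-alkene, while the hindered, iodine-bearing trisubstituted alkene should not engage the carbene (so the ring closure to methylcyclopentene expected for citronellene itself is avoided) and neither allylic stereocentre is touched.

Step 5
Reactants: 7 methyl (2S,3E,5S,8Z)-9-iodo-2-methoxy-5-methyldeca-3,8-dienoate
Product: 9 (3S,4E,6S,9Z)-10-iodo-3-methoxy-6-methylundeca-4,9-dien-2-one, via Weinreb amide 8 (not isolated)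
Conditions: MeNH(OMe)·HCl, i-PrMgCl, THF, −20 °C; then MeMgBr, −20 → 0 °C; aq NH4Cl
Reagents that add atoms: methylmagnesium bromide, C[Mg]Br; N,O-dimethylhydroxylamine hydrochloride, CNOC.Cl (atoms held in 8 only)
Why: One-pot Weinreb ketone synthesis, in which the chelated tetrahedral adduct stops at the ketone stage; the low temperature protects the α-stereocentre and the alkenyl iodide does not exchange with these Grignard reagents.

Step 6
Reactants: 10 3-bromofuran
Product: 12 3-(3-chloropropyl)furan, via 3-furyllithium 11 (not isolated)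
Conditions: n-BuLi, THF, −78 °C; then ClCH2CH2CH2I, DMPU, −78 → −40 °C
Reagents that add atoms: 1-chloro-3-iodopropane, ClCCCI; n-butyllithium, [Li]CCCC (lithium held in 11 only)
Why: Bromine–lithium exchange followed by SN2 alkylation at the iodide end of the dihalide; keeping the mixture below −40 °C prevents isomerisation to the 2-lithio species.

Step 7
Reactants: 9 (3S,4E,6S,9Z)-10-iodo-3-methoxy-6-methylundeca-4,9-dien-2-one; 12 3-(3-chloropropyl)furan
Product: 14 (4S,5S,6E,8S,11Z)-1-(furan-3-yl)-12-iodo-5-methoxy-4,8-dimethyltrideca-6,11-dien-4-ol, via Grignard reagent 13 (not isolated)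
Conditions: 12, Mg, THF, 50 °C; then 9, MgBr2·OEt2, THF/CH2Cl2, −78 °C; aq NH4Cl
Reagents that add atoms: magnesium, [Mg] (held in 13 only)
Why: Grignard addition under Cram chelation control, in which magnesium bridges the carbonyl and methoxy oxygens and the nucleophile enters from the face of the α-hydrogen, giving the (4S) carbinol from the (S)-methoxy centre (dr expected ≥10:1).

Step 8
Reactants: 14 (4S,5S,6E,8S,11Z)-1-(furan-3-yl)-12-iodo-5-methoxy-4,8-dimethyltrideca-6,11-dien-4-ol; 15 (S)-2,2-dimethyl-5-oxo-1,3-dioxolane-4-acetic acid (2 equiv)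
Product: 16 (5S)-5-[(2Z,6S,7E,9S,10S)-13-(furan-3-yl)-10-hydroxy-9-methoxy-2,6,10-trimethyltrideca-2,7-dien-1-yl]-2,2-dimethyl-1,3-dioxolan-4-one
Conditions: Ir[dF(CF3)ppy]2(dtbbpy)PF6 (2 mol%), NiCl2·glyme (10 mol%), dtbbpy (15 mol%), K2HPO4 (2.5 equiv), degassed DMSO, 450 nm LEDs, 25 °C
Reagents that add atoms: none
Why: Proposed new method: Ir/Ni metallaphotoredox decarboxylative C(sp3)–C(sp2) coupling, applied for the first time to a non-stabilised, β-oxygenated primary carboxylate (the malic acid acetonide as a chiral radical synthon for the lactone CH2–C5 unit) and a fully substituted (Z)-2-iodoalk-2-ene carrying a free tertiary alcohol and a furan; the excited trivalent iridium complex oxidises the potassium carboxylate, loss of CO2 gives the primary radical, which has no alkene in reach and no favourable β-scission, zerovalent nickel inserts into the carbon–iodine bond with retention, the alkenylnickel halide captures the radical to give a trivalent alkyl(alkenyl)nickel species that reductively eliminates, and the divalent iridium returns monovalent nickel to the zerovalent state; the malic stereocentre is one carbon away from the radical and the Z geometry is carried over from 14; closest known reaction type: Ir/Ni decarboxylative vinylation of α-oxy and α-amino acids and nickel-catalysed decarboxylative alkenylation of redox-active esters.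

Step 9
Reactants: 16 (5S)-5-[(2Z,6S,7E,9S,10S)-13-(furan-3-yl)-10-hydroxy-9-methoxy-2,6,10-trimethyltrideca-2,7-dien-1-yl]-2,2-dimethyl-1,3-dioxolan-4-one
Product: 18 (5S)-5-[(2Z,6S,7E,9S,10S)-13-(furan-3-yl)-10-hydroxy-9-methoxy-2,6,10-trimethyltrideca-2,7-dien-1-yl]-4-hydroxy-3-methylfuran-2(5H)-one, via hydroxy keto ester 17 (not isolated)
Conditions: EtCO2Et, LiN(i-Pr)2 (4 equiv), THF, −78 °C; then 16, −78 → 25 °C; 1 M HCl to pH 3, 0 °C
Reagents that add atoms: ethyl propanoate, CCC(=O)OCC
Why: Claisen-type acylation of the ester enolate by the dioxolanone carbonyl with loss of acetone, then lactonisation of the γ-alkoxide onto the ethyl ester (a Dieckmann-like closure) to the 3-methyltetronic acid; C5 comes unchanged from L-malic acid because carbonyl attack at −78 °C outruns deprotonation at C5 and the product is protected as its tetronate anion.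

## Compound list

1 | (S)-β-citronellene, (3S)-3,7-dimethylocta-1,6-diene | C=C[C@@H](C)CCC=C(C)C | starting material
2 | 3,3-dimethyl-5-[(3S)-3-methylpent-4-en-1-yl]-1,2,4-trioxolane (not isolated) | C=C[C@@H](C)CCC1OOC(C)(C)O1 | intermediate
3 | (S)-4-methylhex-5-enal | C=C[C@@H](C)CCC=O | intermediate
4 | (3S,6Z)-7-iodo-3-methylocta-1,6-diene | C=C[C@@H](C)CC/C=C(/C)I | intermediate
5 | methyl (S)-2-hydroxybut-3-enoate | O[C@@H](C=C)C(=O)OC | starting material
6 | methyl (S)-2-methoxybut-3-enoate | CO[C@@H](C=C)C(=O)OC | intermediate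
7 | methyl (2S,3E,5S,8Z)-9-iodo-2-methoxy-5-methyldeca-3,8-dienoate | CO[C@@H](/C=C/[C@@H](C)CC/C=C(/C)I)C(=O)OC | intermediate
8 | (2S,3E,5S,8Z)-9-iodo-N,2-dimethoxy-N,5-dimethyldeca-3,8-dienamide (not isolated) | CO[C@@H](/C=C/[C@@H](C)CC/C=C(/C)I)C(=O)N(C)OC | intermediate
9 | (3S,4E,6S,9Z)-10-iodo-3-methoxy-6-methylundeca-4,9-dien-2-one | CO[C@@H](/C=C/[C@@H](C)CC/C=C(/C)I)C(C)=O | intermediate
10 | 3-bromofuran | Brc1ccoc1 | starting material
11 | 3-furyllithium (not isolated) | [Li]c1ccoc1 | intermediate
12 | 3-(3-chloropropyl)furan | ClCCCc1ccoc1 | intermediate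
13 | [3-(furan-3-yl)propyl]magnesium chloride (not isolated) | Cl[Mg]CCCc1ccoc1 | intermediate
14 | (4S,5S,6E,8S,11Z)-1-(furan-3-yl)-12-iodo-5-methoxy-4,8-dimethyltrideca-6,11-dien-4-ol | CO[C@@H](/C=C/[C@@H](C)CC/C=C(/C)I)[C@@](C)(O)CCCc1ccoc1 | intermediate
15 | (S)-2,2-dimethyl-5-oxo-1,3-dioxolane-4-acetic acid | OC(=O)C[C@@H]1OC(C)(C)OC1=O | starting material
16 | (5S)-5-[(2Z,6S,7E,9S,10S)-13-(furan-3-yl)-10-hydroxy-9-methoxy-2,6,10-trimethyltrideca-2,7-dien-1-yl]-2,2-dimethyl-1,3-dioxolan-4-one | CO[C@@H](/C=C/[C@@H](C)CC/C=C(/C)C[C@@H]1OC(C)(C)OC1=O)[C@@](C)(O)CCCc1ccoc1 | intermediate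
17 | ethyl (4S,6Z,10S,11E,13S,14S)-17-(furan-3-yl)-4,14-dihydroxy-13-methoxy-2,6,10,14-tetramethyl-3-oxoheptadeca-6,11-dienoate (not isolated) | CO[C@@H](/C=C/[C@@H](C)CC/C=C(/C)C[C@H](O)C(=O)C(C)C(=O)OCC)[C@@](C)(O)CCCc1ccoc1 | intermediate
18 | (5S)-5-[(2Z,6S,7E,9S,10S)-13-(furan-3-yl)-10-hydroxy-9-methoxy-2,6,10-trimethyltrideca-2,7-dien-1-yl]-4-hydroxy-3-methylfuran-2(5H)-one (CNP0305089.2) | CO[C@@H](/C=C/[C@@H](C)CC/C=C(/C)C[C@@H]1OC(=O)C(C)=C1O)[C@@](C)(O)CCCc1ccoc1 | target

## Step count and risks

Total steps: 9. Longest linear sequence: 7 (steps 1, 2, 4, 5, 7, 8, 9 from compound 1).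

Steps most likely to fail:

**Step 4 (cross metathesis).** Both partners are branched at the allylic carbon, and the iodoalkene of 4 may still divert or kill the ruthenium carbene. The fallback sets out from 3 and 6 and runs the metathesis before the iodoalkene exists. Aldehyde 3 and ester 6 are cross-metathesised with the same ruthenium catalyst to give methyl (2S,3E,5S)-2-methoxy-5-methyl-8-oxooct-3-enoate F1. The iodo-olefination of step 2 is then applied to F1 at −78 °C, where the ylide attacks only the aldehyde, and the route is rejoined at 7.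

**Step 8 (the proposed new photochemical coupling).** Oxidation of the primary carboxylate may be slow, or the alkenylnickel intermediate may be reduced instead of coupled. The fallback uses known chemistry and sets out from 15. The acid is esterified with N-hydroxyphthalimide and N,N'-diisopropylcarbodiimide to the redox-active ester 1,3-dioxoisoindolin-2-yl 2-[(4S)-2,2-dimethyl-5-oxo-1,3-dioxolan-4-yl]acetate F2. F2 is joined to iodide 14 by nickel-electrocatalytic decarboxylative alkenylation (NiCl2·6H2O, 2,2′-bipyridine, AgNO3, Mg anode, carbon cathode, DMF, constant current, 25 °C). This is a reductive cross-electrophile coupling rather than an oxidative decarboxylation, and it comes back to the route at 16.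

**Step 9 (one-pot tetronic acid formation).** The enolate may deprotonate C5 of the dioxolanone and erode the malic stereocentre, or lactonisation may stall at 17. The fallback sets out from 16 and builds the ring by the classical stepwise Dieckmann route. Methanolysis (K2CO3, MeOH, 0 °C) gives methyl (2S,4Z,8S,9E,11S,12S)-15-(furan-3-yl)-2,12-dihydroxy-11-methoxy-4,8,12-trimethylpentadeca-4,9-dienoate F3. Selective acylation of the secondary hydroxyl (propanoic anhydride, DMAP, pyridine, 0 °C; the tertiary alcohol is left) gives methyl (2S,4Z,8S,9E,11S,12S)-15-(furan-3-yl)-12-hydroxy-11-methoxy-4,8,12-trimethyl-2-(propanoyloxy)pentadeca-4,9-dienoate F4. Dieckmann cyclisation of F4 (LiN(SiMe3)2, THF, −78 → 0 °C, then acid) comes back to the route at the target 18.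

## Further compounds

F1 | step 4 | methyl (2S,3E,5S)-2-methoxy-5-methyl-8-oxooct-3-enoate | CO[C@@H](/C=C/[C@@H](C)CCC=O)C(=O)OC
F2 | step 8 | 1,3-dioxoisoindolin-2-yl 2-[(4S)-2,2-dimethyl-5-oxo-1,3-dioxolan-4-yl]acetate | O=C(C[C@@H]1OC(C)(C)OC1=O)ON1C(=O)c2ccccc2C1=O
F3 | step 9 | methyl (2S,4Z,8S,9E,11S,12S)-15-(furan-3-yl)-2,12-dihydroxy-11-methoxy-4,8,12-trimethylpentadeca-4,9-dienoate | CO[C@@H](/C=C/[C@@H](C)CC/C=C(/C)C[C@H](O)C(=O)OC)[C@@](C)(O)CCCc1ccoc1
F4 | step 9 | methyl (2S,4Z,8S,9E,11S,12S)-15-(furan-3-yl)-12-hydroxy-11-methoxy-4,8,12-trimethyl-2-(propanoyloxy)pentadeca-4,9-dienoate | CO[C@@H](/C=C/[C@@H](C)CC/C=C(/C)C[C@H](OC(=O)CC)C(=O)OC)[C@@](C)(O)CCCc1ccoc1
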